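Readings and results were computed on assumed constants, and the scatter is random.

**At the bench.** At 68 s, the last reading, the teal flask holds c(Xp) = 172.5 mM, made from 250 mM of Xa with 25.0 mM of Xc charged. That is 6.90 turnovers: the turnover number, Xp made per Xc charged.

common to all: Xa 250 mM

| flask | Xc | time |
|---|---|---|
| teal | 25.0 mM |  |
| amber | 75.0 mM |  |
| ochre | 25.0 mM | 200 s |

| teal run: time / s | teal run: [Xp] / mM | amber run: time / s | amber run: [Xp] / mM |
|---|---|---|---|
| 9.7 | 42.2 | 9.7 | 93.6 |
| 19 | 73.5 | 19 | 148.9 |
| 29 | 102.4 | 29 | 185.6 |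
| 39 | 126.7 | 39 | 207.9 |
| 49 | 144.7 | 49 | 221.9 |
| 58 | 160.4 | 58 | 230.6 |
| 68 | 172.5 | 68 | 236.2 |

(standard deviation of a reading: 0.8 mM)

- order of the initial rate in [Xc], near the charge of the teal run, the rate being that where two percent of its Xa are Xp
- Xp in the ochre run at 200 s, as a share of the Xa charged

- Overall: Xa -> Xp, with Xc as catalyst.
- Constant volume, constant temperature.
- An order is taken over about fifteen percent of the charge, up and down.

**Ochre ahead.** The ochre flask has the teal charge, so its turnover number can reach 10.0 when its Xa has turned. I read it as teal carried on, with 3.10 turnovers still open at 68 s. Teal's last two readings give a first-order constant for Xa of 0.0145 s⁻¹, a reading with scatter. Held to 200 s, it shrinks the open gap to 0.457, so I expect 9.54 turnovers, or 95.4%.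

**Hands off.** Leave the ochre charge alone, because Xc moves the curve: amber, with 75.0 mM of Xc, stands higher than teal at 68 s, at 236.2 mM against 172.5 mM.

**The forecast.** It gives order 0.85 and 94%, or 9.40 turnovers, lower than my figure. Its ground: “The sag therefore follows time, not conversion”.

**The flask.** It gives order 0.85 and 95.9%, from these steps:

    Xc + Xa → Xp + Xc (0.6360 L mol⁻¹ s⁻¹)
    Xa → Xp (0.002720 s⁻¹)
    2 Xc → 2 G (0.04180 L mol⁻¹ s⁻¹)

**In turnovers.** The ochre flask reaches 9.59 of its 10.0 turnovers at 200 s. At equal Xp made, amber's rate is 2.7 times teal's, on 3.00 times the Xc. Amber reaches half its Xa at 14.3 s, which is 1.67 turnovers counted as all Xp made per Xc charged, and teal at 38.5 s, which is 5.00.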